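**Retrosynthetic overview**
- The formyl group goes on last: the deformyl depside has a single aromatic C–H (C5 of the acyl ring), so a Rieche formylation there is regiochemically unambiguous.
- The depside ester is cut into 2,4-bis(benzyloxy)-3,6-dimethylbenzoic acid (ring A) and methyl 2,4-dihydroxy-3,5,6-trimethylbenzoate (ring B); they are joined by TFAA acylation, then debenzylated.
- Both halves come from one arene, methyl 2,4-dihydroxy-3,6-dimethylbenzoate. Ring B needs C5 formylation and deoxygenation to methyl; ring A needs O-benzylation and saponification.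
- That arene comes from dimethyl malonate and (E)-hex-4-en-3-one: intermolecular Michael addition (key C–C bond), Dieckmann-type Claisen ring closure, then chlorination and dehydrochlorination.
- Ring order: the one six-membered carbocycle is built first and aromatised; it serves as both benzene rings, and no further ring is formed.

Assumption: the target has no stereogenic element, so the drawn structure is the single compound required; the sp3 stereocentres of the pre-aromatic and chloro-ether intermediates form unselectively and are erased.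

**Step 1**
Reactants: 1 dimethyl malonate; 2 (E)-hex-4-en-3-one
Product: 4 methyl 3,6-dimethyl-2,4-dioxocyclohexane-1-carboxylate, via keto diester 3 (not isolated)
Conditions: NaOMe (1.1 equiv), MeOH, reflux; then aq. HCl, 0 °C
Reagents that add atoms: none
Why: Tandem intermolecular Michael addition of the malonate anion to the enone β-carbon (the key C–C bond) and intramolecular Claisen (Dieckmann-type) condensation of the ethyl-ketone enolate onto one ester, driven by formation of the stable β-diketone enolate; the stereocentres are uncontrolled and are erased on aromatisation.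

**Step 2**
Reactants: 4 methyl 3,6-dimethyl-2,4-dioxocyclohexane-1-carboxylate
Product: 5 methyl 3-chloro-3,6-dimethyl-2,4-dioxocyclohexane-1-carboxylate
Conditions: SO2Cl2 (1.0 equiv), CH2Cl2, 0 °C → rt
Reagents that add atoms: sulfuryl chloride, O=S(=O)(Cl)Cl
Why: Electrophilic α-chlorination of the enolised cyclic 1,3-dione at C3, its most nucleophilic carbon, brings the ring to the arene oxidation level irreversibly and without over-halogenation.

**Step 3**
Reactants: 5 methyl 3-chloro-3,6-dimethyl-2,4-dioxocyclohexane-1-carboxylate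
Product: 6 methyl 2,4-dihydroxy-3,6-dimethylbenzoate
Conditions: HCl (cat., 4 M in dioxane), DMF, 100 °C
Reagents that add atoms: none
Why: Dehydrochlorinative aromatisation of a 2-chloro-2-alkylcyclohexane-1,3-dione (acid-catalysed enolisation, allylic chlorine shift, loss of HCl, tautomerisation), driven by aromatic stabilisation.

**Step 4**
Reactants: 6 methyl 2,4-dihydroxy-3,6-dimethylbenzoate (part of the batch)
Product: 8 methyl 5-formyl-2,4-dihydroxy-3,6-dimethylbenzoate, via chloro(methoxy)methyl arene 7 (not isolated)
Conditions: Cl2CHOMe (1.5 equiv), TiCl4 (3 equiv), CH2Cl2, −10 → 0 °C; then ice/1 M HCl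
Reagents that add atoms: dichloromethyl methyl ether, COC(Cl)Cl; water, O
Why: Rieche formylation (titanium-phenoxide-directed electrophilic aromatic substitution) can only attack C5, the sole free position, which is ortho to 4-OH and para to 2-OH, and aqueous acid hydrolyses the α-chloro ether to the aldehyde.

**Step 5**
Reactants: 8 methyl 5-formyl-2,4-dihydroxy-3,6-dimethylbenzoate
Product: 10 methyl 2,4-dihydroxy-3,5,6-trimethylbenzoate, via benzylic alcohol 9 (not isolated)
Conditions: Et3SiH (3 equiv), TFA/CH2Cl2 (1:1), 0 °C → rt
Reagents that add atoms: none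
Why: Ionic hydrogenation, in which the ortho/para-hydroxy-stabilised benzylic cation forms readily in TFA and takes hydride from the silane twice (ArCHO → ArCH2OH → ArCH3), leaving the ester untouched and, on a fully substituted ring, with no Friedel–Crafts dimerisation.

**Step 6**
Reactants: 6 methyl 2,4-dihydroxy-3,6-dimethylbenzoate (remainder of the batch)
Product: 12 methyl 2,4-bis(benzyloxy)-3,6-dimethylbenzoate, via 4-O-benzyl ether 11 (not isolated)
Conditions: BnBr (2.5 equiv), K2CO3, DMF, 70 °C
Reagents that add atoms: benzyl bromide, BrCc1ccccc1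
Why: Williamson etherification, in which the free 4-OH reacts first and the hydrogen-bonded 2-OH follows with excess bromide in hot DMF, so the acid cannot self-acylate in the coupling.

**Step 7**
Reactants: 12 methyl 2,4-bis(benzyloxy)-3,6-dimethylbenzoate
Product: 13 2,4-bis(benzyloxy)-3,6-dimethylbenzoic acid
Conditions: KOH (10 equiv), DMSO/H2O (4:1), 90 °C; then 1 M HCl, 0 °C
Reagents that add atoms: potassium hydroxide, [K+].[OH-]
Why: Saponification (BAc2) of the di-ortho-substituted ester succeeds with poorly solvated hydroxide in DMSO, the benzyl ethers are inert, and cold acidification avoids decarboxylation.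

**Step 8**
Reactants: 13 2,4-bis(benzyloxy)-3,6-dimethylbenzoic acid; 10 methyl 2,4-dihydroxy-3,5,6-trimethylbenzoate
Product: 15 methyl 4-{[2,4-bis(benzyloxy)-3,6-dimethylbenzoyl]oxy}-2-hydroxy-3,5,6-trimethylbenzoate, via mixed trifluoroacetic anhydride 14 (not isolated)
Conditions: TFAA (4 equiv), toluene, rt; then aq. NaHCO3
Reagents that add atoms: none
Why: TFAA-mediated esterification through the mixed anhydride (in equilibrium with the electron-rich, sterically small acylium ion) acylates the flanked 4-OH, whereas the 2-OH is deactivated by its hydrogen bond to the ester carbonyl and any aryl trifluoroacetate is cleaved on bicarbonate work-up.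

**Step 9**
Reactants: 15 methyl 4-{[2,4-bis(benzyloxy)-3,6-dimethylbenzoyl]oxy}-2-hydroxy-3,5,6-trimethylbenzoate
Product: 16 methyl 4-[(2,4-dihydroxy-3,6-dimethylbenzoyl)oxy]-2-hydroxy-3,5,6-trimethylbenzoate
Conditions: H2 (1 atm), 10% Pd/C, EtOAc, rt
Reagents that add atoms: none
Why: Catalytic hydrogenolysis removes both benzyl ethers, the aryl and methyl esters are stable to it, and no reducible aldehyde is present yet.

**Step 10**
Reactants: 16 methyl 4-[(2,4-dihydroxy-3,6-dimethylbenzoyl)oxy]-2-hydroxy-3,5,6-trimethylbenzoate
Product: 18 isopseudocyphellarin A, via chloro(methoxy)methyl depside 17 (not isolated)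
Conditions: Cl2CHOMe (2 equiv), TiCl4 (5 equiv), CH2Cl2, −10 → 0 °C; then ice/1 M HCl
Reagents that add atoms: dichloromethyl methyl ether, COC(Cl)Cl; water, O
Why: Rieche formylation as in step 4, where 16 has exactly one aromatic C–H (C5 of the acyl ring, ortho to 4-OH and para to 2-OH, ring B being fully substituted) and the depside ester tolerates TiCl4 at or below 0 °C.

**Compound list**
1 | dimethyl malonate | COC(=O)CC(=O)OC | starting material
2 | (E)-hex-4-en-3-one | CCC(=O)/C=C/C | starting material
3 | dimethyl 2-(4-oxohexan-2-yl)propanedioate (racemic) | COC(=O)C(C(=O)OC)C(C)CC(=O)CC | intermediate (not isolated)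
4 | methyl 3,6-dimethyl-2,4-dioxocyclohexane-1-carboxylate (racemic, diastereomer and enol mixture) | COC(=O)C1C(C)CC(=O)C(C)C1=O | intermediate
5 | methyl 3-chloro-3,6-dimethyl-2,4-dioxocyclohexane-1-carboxylate (racemic, diastereomer mixture) | COC(=O)C1C(C)CC(=O)C(C)(Cl)C1=O | intermediate
6 | methyl 2,4-dihydroxy-3,6-dimethylbenzoate | COC(=O)c1c(C)cc(O)c(C)c1O | intermediate
7 | methyl 5-[chloro(methoxy)methyl]-2,4-dihydroxy-3,6-dimethylbenzoate (racemic, titanium-bound in the flask) | COC(=O)c1c(C)c(C(Cl)OC)c(O)c(C)c1O | intermediate (not isolated)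
8 | methyl 5-formyl-2,4-dihydroxy-3,6-dimethylbenzoate | COC(=O)c1c(C)c(C=O)c(O)c(C)c1O | intermediate
9 | methyl 2,4-dihydroxy-5-(hydroxymethyl)-3,6-dimethylbenzoate | COC(=O)c1c(C)c(CO)c(O)c(C)c1O | intermediate (not isolated)
10 | methyl 2,4-dihydroxy-3,5,6-trimethylbenzoate | COC(=O)c1c(C)c(C)c(O)c(C)c1O | intermediate
11 | methyl 4-(benzyloxy)-2-hydroxy-3,6-dimethylbenzoate | COC(=O)c1c(C)cc(OCc2ccccc2)c(C)c1O | intermediate (not isolated)
12 | methyl 2,4-bis(benzyloxy)-3,6-dimethylbenzoate | COC(=O)c1c(C)cc(OCc2ccccc2)c(C)c1OCc3ccccc3 | intermediate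
13 | 2,4-bis(benzyloxy)-3,6-dimethylbenzoic acid | OC(=O)c1c(C)cc(OCc2ccccc2)c(C)c1OCc3ccccc3 | intermediate
14 | 2,4-bis(benzyloxy)-3,6-dimethylbenzoic trifluoroacetic anhydride | O=C(OC(=O)C(F)(F)F)c1c(C)cc(OCc2ccccc2)c(C)c1OCc3ccccc3 | intermediate (not isolated)
15 | methyl 4-{[2,4-bis(benzyloxy)-3,6-dimethylbenzoyl]oxy}-2-hydroxy-3,5,6-trimethylbenzoate | COC(=O)c1c(C)c(C)c(OC(=O)c2c(C)cc(OCc3ccccc3)c(C)c2OCc4ccccc4)c(C)c1O | intermediate
16 | methyl 4-[(2,4-dihydroxy-3,6-dimethylbenzoyl)oxy]-2-hydroxy-3,5,6-trimethylbenzoate | COC(=O)c1c(C)c(C)c(OC(=O)c2c(C)cc(O)c(C)c2O)c(C)c1O | intermediate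
17 | methyl 4-({5-[chloro(methoxy)methyl]-2,4-dihydroxy-3,6-dimethylbenzoyl}oxy)-2-hydroxy-3,5,6-trimethylbenzoate (racemic, titanium-bound in the flask) | COC(=O)c1c(C)c(C)c(OC(=O)c2c(C)c(C(Cl)OC)c(O)c(C)c2O)c(C)c1O | intermediate (not isolated)
18 | isopseudocyphellarin A, methyl 4-[(5-formyl-2,4-dihydroxy-3,6-dimethylbenzoyl)oxy]-2-hydroxy-3,5,6-trimethylbenzoate (achiral) | COC(=O)c1c(C)c(C)c(OC(=O)c2c(C)c(C=O)c(O)c(C)c2O)c(C)c1O | target

**Totals**
Total step count: 10. Longest linear sequence: 8 steps (steps 1–3, then 4–5 or 6–7, then 8–10).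

**Three steps most likely to fail, with fallbacks**

Step 3, the thermal dehydrochlorination, may be incomplete or may cost the β-keto ester before the ring aromatises. The fallback sets out from 4 and comes back at 6. Bromine (2.2 equiv) in acetic acid at rt brominates C3 to give methyl 3-bromo-3,6-dimethyl-2,4-dioxocyclohexane-1-carboxylate F1. F1 loses HBr spontaneously to the arene, which is brominated in the same flask at its free position to give crystalline methyl 5-bromo-2,4-dihydroxy-3,6-dimethylbenzoate F2. Hydrogenolysis of the C–Br bond (H2, Pd/C, NaOAc, MeOH) then gives 6. This is over-halogenation followed by reduction, in place of a single halogenation and elimination.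

Step 8 joins a di-ortho-substituted acid to a phenol flanked by two methyl groups, so conversion or 4-O/2-O selectivity may be poor. The fallback sets out from 13 and comes back at 15. Oxalyl chloride with catalytic DMF in CH2Cl2 converts 13 into the isolated 2,4-bis(benzyloxy)-3,6-dimethylbenzoyl chloride F3. F3 then acylates the more acidic, non-chelated 4-OH of 10 under nucleophilic catalysis (Et3N, DMAP, CH2Cl2, reflux) to give 15. A preformed acyl chloride with base replaces the acidic mixed-anhydride activation.

Step 10 exposes the free depside to TiCl4, which may give low conversion or ester cleavage. The fallback sets out from 8 and comes back at 18, with the formyl group in place before the depside bond is made. Cold concentrated H2SO4 cleaves the hindered methyl ester of 8 through the acylium ion (AAc1, poured onto ice) to give 5-formyl-2,4-dihydroxy-3,6-dimethylbenzoic acid F4. F4 is condensed with 10 using TFAA in toluene through 5-formyl-2,4-dihydroxy-3,6-dimethylbenzoic trifluoroacetic anhydride F5, which gives 18 directly and bypasses 12–17.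

**Further compounds**
F1 | step 3 | methyl 3-bromo-3,6-dimethyl-2,4-dioxocyclohexane-1-carboxylate | COC(=O)C1C(C)CC(=O)C(C)(Br)C1=O
F2 | step 3 | methyl 5-bromo-2,4-dihydroxy-3,6-dimethylbenzoate | COC(=O)c1c(C)c(Br)c(O)c(C)c1O
F3 | step 8 | 2,4-bis(benzyloxy)-3,6-dimethylbenzoyl chloride | O=C(Cl)c1c(C)cc(OCc2ccccc2)c(C)c1OCc3ccccc3
F4 | step 10 | 5-formyl-2,4-dihydroxy-3,6-dimethylbenzoic acid | OC(=O)c1c(C)c(C=O)c(O)c(C)c1O
F5 | step 10 | 5-formyl-2,4-dihydroxy-3,6-dimethylbenzoic trifluoroacetic anhydride | O=C(OC(=O)C(F)(F)F)c1c(C)c(C=O)c(O)c(C)c1O
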